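**Retrosynthetic overview**
1. The target comes from saponification of the side-chain methyl ester of a spiro diester. The spiro-dihydrofuran ring is closed last, by acid-catalysed addition of a tertiary carbinol to the neighbouring tropone carbonyl with loss of methanol.
2. That carbinol comes from a nickel-catalysed reductive C(sp2)–C(sp3) coupling of a 2-bromotropone ester (fragment B) with a spiro-epoxide (fragment A) at its CH2 terminus. This is the fragment union and the key bond.
3. Fragment B: the seven-membered ring is made by dibromocarbene ring expansion of the Birch diene of 2,5-dimethylresorcinol dimethyl ether (from resorcinol). The ester is added by enol-ether acylation, then the ring is dehydrogenated.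
4. Fragment A: from 2-methylcyclohexenone by asymmetric conjugate addition, imine Michael addition (quaternary centre), methylation, hydration, methylenation and face-selective epoxidation (spiro centre).
5. Ring order: the cyclohexane ring is bought, the tropone ring is made in fragment B, and the dihydrofuran ring is formed after the coupling.

Assumption: the target is the free hydroxy acid with configuration 1'S,2'R,3'S,6'S as drawn; MeI, CHBr3, Cl3CCOCl and similar one-carbon donors are treated as reagents.

**Fragment A (steps 1–6)**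

Step 1
Reactants: 1 2-methylcyclohex-2-en-1-one; 2 isopropenylmagnesium bromide
Product: 4 (3S)-2-methyl-3-(prop-1-en-2-yl)cyclohexan-1-one (C2 epimers), via magnesium enolate 3 (not isolated)
Conditions: Cu(OTf)2 (3 mol%), chiral NHC ligand (4 mol%, enantiomer giving 3S), Et2O, −30 °C; aq NH4Cl
Reagents that add atoms: none
Why: Copper-catalysed asymmetric conjugate addition of a Grignard reagent to an α-substituted cyclic enone; the ligand-bound alkenylcopper species selects the enone face and sets C3 as S, while C2 is not controlled and is erased in step 2.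

Step 2
Reactants: 4 (3S)-2-methyl-3-(prop-1-en-2-yl)cyclohexan-1-one; 5 methyl acrylate
Product: 8 methyl 3-[(1R,6R)-1-methyl-2-oxo-6-(prop-1-en-2-yl)cyclohexyl]propanoate, via benzyl imine 6 (not isolated), via Michael adduct imine 7 (not isolated)
Conditions: BnNH2, 4 Å MS, PhMe, 80 °C; then 5, 60 °C; then 10% aq AcOH, THF, rt
Reagents that add atoms: water, O
Why: d'Angelo-type imine Michael addition in which the more substituted secondary enamine tautomer adds to the acrylate at the methyl-bearing carbon anti to the neighbouring isopropenyl group, setting the quaternary centre (1R) with the propanoate chain trans to isopropenyl.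

Step 3
Reactants: 8 methyl 3-[(1R,6R)-1-methyl-2-oxo-6-(prop-1-en-2-yl)cyclohexyl]propanoate
Product: 11 methyl 3-[(1R,3S,6R)-1,3-dimethyl-2-oxo-6-(prop-1-en-2-yl)cyclohexyl]propanoate, via lithium enolate 9 (not isolated), via C3 epimer mixture 10 (not isolated)
Conditions: LiN(iPr)2, THF, −78 °C; MeI, −78 → −20 °C; then NaOMe (cat.), MeOH, rt
Reagents that add atoms: iodomethane, CI
Why: Kinetic enolate alkylation at the only enolisable ketone position (the ketone is deprotonated ahead of the ester at −78 °C), followed by base equilibration that places the new methyl equatorial (3S) because the axial epimer clashes 1,3-diaxially with the axial methyl of the quaternary carbon.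

Step 4
Reactants: 11 methyl 3-[(1R,3S,6R)-1,3-dimethyl-2-oxo-6-(prop-1-en-2-yl)cyclohexyl]propanoate
Product: 12 methyl 3-[(1R,3S,6S)-6-(2-hydroxypropan-2-yl)-1,3-dimethyl-2-oxocyclohexyl]propanoate
Conditions: Co(acac)2 (10 mol%), PhSiH3, O2 (1 atm), i-PrOH/THF, rt
Reagents that add atoms: dioxygen, O=O
Why: Mukaiyama hydration (hydrogen-atom transfer to the 1,1-disubstituted alkene, trapping of the tertiary radical by O2, reduction) gives the Markovnikov tertiary alcohol without touching ketone or ester and creates no new stereocentre (the descriptor changes only by priority).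

Step 5
Reactants: 12 methyl 3-[(1R,3S,6S)-6-(2-hydroxypropan-2-yl)-1,3-dimethyl-2-oxocyclohexyl]propanoate
Product: 13 methyl 3-[(1R,3S,6S)-6-(2-hydroxypropan-2-yl)-1,3-dimethyl-2-methylidenecyclohexyl]propanoate
Conditions: Zn, CH2Br2, TiCl4 (excess reagent), THF/CH2Cl2, 0 °C → rt
Reagents that add atoms: dibromomethane, BrCBr
Why: Lombardo methylenation is non-basic, so the hindered, enolisable ketone is converted without epimerising the α-methyl centre and without attacking the ester; the tertiary hydroxyl is carried as its metal alkoxide and returns on work-up.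

Step 6
Reactants: 13 methyl 3-[(1R,3S,6S)-6-(2-hydroxypropan-2-yl)-1,3-dimethyl-2-methylidenecyclohexyl]propanoate
Product: 14 methyl 3-[(3S,4R,5S,8S)-5-(2-hydroxypropan-2-yl)-4,8-dimethyl-1-oxaspiro[2.5]octan-4-yl]propanoate
Conditions: DMDO, acetone, 0 °C
Reagents that add atoms: dimethyldioxirane, CC1(C)OO1
Why: Sterically controlled epoxidation of the exocyclic alkene from the face opposite the axial methyl on the adjacent quaternary carbon (axial attack) places the epoxide oxygen axial and sets the future spiro centre (3S); the neutral oxidant avoids epoxide opening by the free tertiary alcohol.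

**Fragment B (steps 7–14)**

Step 7
Reactants: 15 resorcinol
Product: 16 1,3-dimethoxybenzene
Conditions: MeI, K2CO3, acetone, reflux
Reagents that add atoms: iodomethane, CI
Why: Williamson O-methylation of both phenols.

Step 8
Reactants: 16 1,3-dimethoxybenzene
Product: 18 1,3-dimethoxy-2-methylbenzene, via aryllithium 17 (not isolated)
Conditions: n-BuLi, THF, 0 °C → rt; MeI, 0 °C
Reagents that add atoms: iodomethane, CI
Why: Directed ortho-metalation occurs only at the position flanked by both methoxy groups, and the aryllithium is methylated.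

Step 9
Reactants: 18 1,3-dimethoxy-2-methylbenzene
Product: 19 2-(3,5-dimethoxy-4-methylphenyl)-4,4,5,5-tetramethyl-1,3,2-dioxaborolane
Conditions: [Ir(OMe)(cod)]2 (1.5 mol%), 4,4'-di-tert-butyl-2,2'-bipyridine (3 mol%), B2pin2 (0.55 equiv), hexane, 60 °C
Reagents that add atoms: bis(pinacolato)diboron, CC1(C)OB(OC1(C)C)B1OC(C)(C)C(C)(C)O1
Why: Sterically governed iridium-catalysed aromatic C–H borylation goes to the only C–H that has no ortho substituent (C5).

Step 10
Reactants: 19 2-(3,5-dimethoxy-4-methylphenyl)-4,4,5,5-tetramethyl-1,3,2-dioxaborolane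
Product: 20 1,3-dimethoxy-2,5-dimethylbenzene
Conditions: Pd2(dba)3 (2 mol%), P(o-tol)3 (8 mol%), K2CO3, MeI, DMF/H2O, 60 °C
Reagents that add atoms: iodomethane, CI
Why: Suzuki–Miyaura methylation of the aryl boronate with iodomethane installs the second ring methyl.

Step 11
Reactants: 20 1,3-dimethoxy-2,5-dimethylbenzene
Product: 21 1,5-dimethoxy-3,6-dimethylcyclohexa-1,4-diene (cis/trans mixture)
Conditions: Li, NH3(l), THF, t-BuOH, −78 °C; then H2O
Reagents that add atoms: none
Why: Birch reduction keeps both methoxy groups on sp2 carbons and protonates the two methyl-bearing carbons, giving the symmetric unconjugated bis-enol ether.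

Step 12
Reactants: 21 1,5-dimethoxy-3,6-dimethylcyclohexa-1,4-diene
Product: 23 2-bromo-6-methoxy-4,7-dimethylcyclohepta-2,5-dien-1-one, via dibromocyclopropane 22 (not isolated)
Conditions: CHBr3 (1.0 equiv), KOtBu, pentane, −30 → 0 °C; then AgNO3, NaHCO3, acetone/H2O, 0 °C → rt
Reagents that add atoms: bromoform, BrC(Br)Br; water, O
Why: Dibromocarbene adds once to one of the two equivalent enol-ether double bonds (the first cyclopropane shields the second), and silver-assisted electrocyclic opening of the alkoxy-dibromocyclopropane with hydrolysis of the oxocarbenium ion expands the ring to the α-bromo enone (Birch-type gem-dihalocyclopropane ring expansion) while the buffer keeps the second enol ether intact.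

Step 13
Reactants: 23 2-bromo-6-methoxy-4,7-dimethylcyclohepta-2,5-dien-1-one
Product: 25 2-bromo-6-methoxy-4,7-dimethyl-5-(trichloroacetyl)cyclohepta-2,4,6-trien-1-one, via trichloroacetyl dienone 24 (not isolated)
Conditions: Cl3CCOCl, pyridine, CH2Cl2, 0 °C; then DDQ, CH2Cl2, 40 °C
Reagents that add atoms: trichloroacetyl chloride, ClC(=O)C(Cl)(Cl)Cl
Why: C-acylation of the remaining enol ether at its β-carbon (the future ester carbon), then DDQ dehydrogenation (hydride abstraction at the doubly allylic CH, proton loss) gives the aromatic tropone before any base can trigger loss of HBr from the bromodienone.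

Step 14
Reactants: 25 2-bromo-6-methoxy-4,7-dimethyl-5-(trichloroacetyl)cyclohepta-2,4,6-trien-1-one
Product: 26 methyl 4-bromo-7-methoxy-2,6-dimethyl-5-oxocyclohepta-1,3,6-triene-1-carboxylate
Conditions: MeOH, K2CO3 (cat.), 0 °C
Reagents that add atoms: methanol, CO
Why: Haloform-type cleavage of the trichloromethyl ketone by methanol gives the methyl ester under conditions too mild to displace the tropone bromide.

**Union and endgame (steps 15–17)**

Step 15
Reactants: 14 methyl 3-[(3S,4R,5S,8S)-5-(2-hydroxypropan-2-yl)-4,8-dimethyl-1-oxaspiro[2.5]octan-4-yl]propanoate; 26 methyl 4-bromo-7-methoxy-2,6-dimethyl-5-oxocyclohepta-1,3,6-triene-1-carboxylate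
Product: 28 methyl 4-{[(1S,2R,3S,6S)-1-hydroxy-3-(2-hydroxypropan-2-yl)-2-(3-methoxy-3-oxopropyl)-2,6-dimethylcyclohexyl]methyl}-7-methoxy-2,6-dimethyl-5-oxocyclohepta-1,3,6-triene-1-carboxylate, via iodohydrin 27 (not isolated)
Conditions: NiBr2(dme) (10 mol%), 4,4'-di-tert-butyl-2,2'-bipyridine (12 mol%), NaI (0.5 equiv), Et3N·HCl (1.2 equiv), Mn powder (2.5 equiv), DMPU, 30 °C
Reagents that add atoms: none
Why: Proposed new method: nickel-catalysed, iodide-relayed reductive coupling of a 2-bromotropone with a 2,2-disubstituted spiro-epoxide at its CH2 terminus, in which triethylammonium iodide opens the epoxide by SN2 at the unhindered CH2 (the fully substituted carbon cannot be attacked and Mn avoids the Lewis-acid hydride-shift rearrangement that zinc salts would cause) so the C–O bond and configuration of the carbinol are untouched, zerovalent nickel–bipyridine inserts into the activated C–Br bond of the vinylogous acyl bromide, the primary β-hydroxyalkyl radical formed by iodine abstraction is captured by the troponyl nickel species, and C(sp2)–C(sp3) reductive elimination from trivalent nickel outruns β-hydroxide loss; the closest known reaction types are the nickel-catalysed cross-electrophile coupling of aryl bromides with alkyl iodides and the iodide-co-catalysed arylation of terminal epoxides, neither shown for halotropones or for epoxides with a fully substituted carbon.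

Step 16
Reactants: 28 methyl 4-{[(1S,2R,3S,6S)-1-hydroxy-3-(2-hydroxypropan-2-yl)-2-(3-methoxy-3-oxopropyl)-2,6-dimethylcyclohexyl]methyl}-7-methoxy-2,6-dimethyl-5-oxocyclohepta-1,3,6-triene-1-carboxylate
Product: 30 methyl (1'S,2'R,3'S,6'S)-3'-(2-hydroxypropan-2-yl)-2'-(3-methoxy-3-oxopropyl)-2',5,6',8-tetramethyl-7-oxo-3,7-dihydrospiro[cyclohepta[b]furan-2,1'-cyclohexane]-6-carboxylate, via cyclic hemiketal 29 (not isolated)
Conditions: PPTS (20 mol%), PhMe, 70 °C
Reagents that add atoms: none
Why: Acid-catalysed 5-exo addition of the tertiary hydroxyl to the adjacent tropone carbonyl, loss of water to an aromatic dialkoxytropylium ion and hydrolysis at the methoxy-bearing carbon (a transposed vinylogous transesterification) closes the dihydrofuran; the carbinol C–O bond is never broken, so the spiro centre keeps the configuration set in step 6, and the remote tertiary alcohol cannot reach the ring.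

Step 17
Reactants: 30 methyl (1'S,2'R,3'S,6'S)-3'-(2-hydroxypropan-2-yl)-2'-(3-methoxy-3-oxopropyl)-2',5,6',8-tetramethyl-7-oxo-3,7-dihydrospiro[cyclohepta[b]furan-2,1'-cyclohexane]-6-carboxylate
Product: 32 CNP0448476.1 = 3-[(1'S,2'R,3'S,6'S)-3'-(2-hydroxypropan-2-yl)-6-(methoxycarbonyl)-2',5,6',8-tetramethyl-7-oxo-3,7-dihydrospiro[cyclohepta[b]furan-2,1'-cyclohexan]-2'-yl]propanoic acid, via lithium carboxylate 31 (not isolated)
Conditions: LiOH·H2O, THF/H2O, 0 °C → rt; then 1 M HCl to pH 4
Reagents that add atoms: lithium hydroxide, [Li+].[OH-]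
Why: Chemoselective saponification of the unhindered aliphatic methyl ester; the tropone ester is flanked by a methyl group and the ring carbonyl and the vinylogous ester carbon is fully substituted, so both resist hydroxide at this temperature, and mild acidification leaves the tertiary alcohol intact.

**Compound list**
1 | 2-methylcyclohex-2-en-1-one | CC1=CCCCC1=O | starting material
2 | isopropenylmagnesium bromide | CC(=C)[Mg]Br | starting material
3 | bromomagnesium enolate of 4 (isopropenyl carbon as in 4) | Br[Mg]OC1=C(C)[C@@H](C(C)=C)CCC1 | intermediate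
4 | (3S)-2-methyl-3-(prop-1-en-2-yl)cyclohexan-1-one, C2 epimer mixture | O=C1CCC[C@H](C(C)=C)C1C | intermediate
5 | methyl acrylate | C=CC(=O)OC | starting material
6 | N-benzyl imine of 4 | c1ccccc1CN=C2CCC[C@H](C(C)=C)C2C | intermediate
7 | N-benzyl imine of 8 | c1ccccc1CN=C2CCC[C@H](C(C)=C)[C@@]2(C)CCC(=O)OC | intermediate
8 | methyl 3-[(1R,6R)-1-methyl-2-oxo-6-(prop-1-en-2-yl)cyclohexyl]propanoate | O=C1CCC[C@H](C(C)=C)[C@@]1(C)CCC(=O)OC | intermediate
9 | lithium enolate of 8 (enolised toward ring C3) | [Li]OC1=CCC[C@H](C(C)=C)[C@@]1(C)CCC(=O)OC | intermediate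
10 | methyl 3-[(1R,6R)-1,3-dimethyl-2-oxo-6-(prop-1-en-2-yl)cyclohexyl]propanoate, C3 epimer mixture | O=C1C(C)CC[C@H](C(C)=C)[C@@]1(C)CCC(=O)OC | intermediate
11 | methyl 3-[(1R,3S,6R)-1,3-dimethyl-2-oxo-6-(prop-1-en-2-yl)cyclohexyl]propanoate | O=C1[C@@H](C)CC[C@H](C(C)=C)[C@@]1(C)CCC(=O)OC | intermediate
12 | methyl 3-[(1R,3S,6S)-6-(2-hydroxypropan-2-yl)-1,3-dimethyl-2-oxocyclohexyl]propanoate | O=C1[C@@H](C)CC[C@H](C(C)(C)O)[C@@]1(C)CCC(=O)OC | intermediate
13 | methyl 3-[(1R,3S,6S)-6-(2-hydroxypropan-2-yl)-1,3-dimethyl-2-methylidenecyclohexyl]propanoate | C=C1[C@@H](C)CC[C@H](C(C)(C)O)[C@@]1(C)CCC(=O)OC | intermediate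
14 | methyl 3-[(3S,4R,5S,8S)-5-(2-hydroxypropan-2-yl)-4,8-dimethyl-1-oxaspiro[2.5]octan-4-yl]propanoate | O1C[C@@]12[C@@H](C)CC[C@H](C(C)(C)O)[C@@]2(C)CCC(=O)OC | intermediate
15 | resorcinol | Oc1cccc(O)c1 | starting material
16 | 1,3-dimethoxybenzene | COc1cccc(OC)c1 | intermediate
17 | (2,6-dimethoxyphenyl)lithium | [Li]c1c(OC)cccc1OC | intermediate
18 | 1,3-dimethoxy-2-methylbenzene | COc1cccc(OC)c1C | intermediate
19 | 2-(3,5-dimethoxy-4-methylphenyl)-4,4,5,5-tetramethyl-1,3,2-dioxaborolane | COc1cc(B2OC(C)(C)C(C)(C)O2)cc(OC)c1C | intermediate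
20 | 1,3-dimethoxy-2,5-dimethylbenzene | COc1cc(C)cc(OC)c1C | intermediate
21 | 1,5-dimethoxy-3,6-dimethylcyclohexa-1,4-diene (cis/trans mixture) | COC1=CC(C)C=C(OC)C1C | intermediate
22 | 7,7-dibromo-1,3-dimethoxy-2,5-dimethylbicyclo[4.1.0]hept-3-ene (stereoisomer mixture) | COC1=CC(C)C2C(Br)(Br)C2(OC)C1C | intermediate
23 | 2-bromo-6-methoxy-4,7-dimethylcyclohepta-2,5-dien-1-one (stereoisomer mixture) | COC1=CC(C)C=C(Br)C(=O)C1C | intermediate
24 | 2-bromo-6-methoxy-4,7-dimethyl-5-(trichloroacetyl)cyclohepta-2,5-dien-1-one (stereoisomer mixture) | COC1=C(C(=O)C(Cl)(Cl)Cl)C(C)C=C(Br)C(=O)C1C | intermediate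
25 | 2-bromo-6-methoxy-4,7-dimethyl-5-(trichloroacetyl)cyclohepta-2,4,6-trien-1-one | COC1=C(C)C(=O)C(Br)=CC(C)=C1C(=O)C(Cl)(Cl)Cl | intermediate
26 | methyl 4-bromo-7-methoxy-2,6-dimethyl-5-oxocyclohepta-1,3,6-triene-1-carboxylate | COC(=O)C1=C(C)C=C(Br)C(=O)C(C)=C1OC | intermediate
27 | methyl 3-[(1R,2S,3S,6S)-2-hydroxy-6-(2-hydroxypropan-2-yl)-2-(iodomethyl)-1,3-dimethylcyclohexyl]propanoate | O[C@@]1(CI)[C@@H](C)CC[C@H](C(C)(C)O)[C@@]1(C)CCC(=O)OC | intermediate
28 | methyl 4-{[(1S,2R,3S,6S)-1-hydroxy-3-(2-hydroxypropan-2-yl)-2-(3-methoxy-3-oxopropyl)-2,6-dimethylcyclohexyl]methyl}-7-methoxy-2,6-dimethyl-5-oxocyclohepta-1,3,6-triene-1-carboxylate | COC(=O)C1=C(C)C=C(C[C@]2(O)[C@@H](C)CC[C@H](C(C)(C)O)[C@@]2(C)CCC(=O)OC)C(=O)C(C)=C1OC | intermediate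
29 | methyl (1'S,2'R,3'S,6'S)-8a-hydroxy-3'-(2-hydroxypropan-2-yl)-7-methoxy-2'-(3-methoxy-3-oxopropyl)-2',5,6',8-tetramethyl-3,8a-dihydrospiro[cyclohepta[b]furan-2,1'-cyclohexane]-6-carboxylate (8a epimers) | COC(=O)C1=C(C)C=C2C[C@]3(OC2(O)C(C)=C1OC)[C@@H](C)CC[C@H](C(C)(C)O)[C@@]3(C)CCC(=O)OC | intermediate
30 | methyl (1'S,2'R,3'S,6'S)-3'-(2-hydroxypropan-2-yl)-2'-(3-methoxy-3-oxopropyl)-2',5,6',8-tetramethyl-7-oxo-3,7-dihydrospiro[cyclohepta[b]furan-2,1'-cyclohexane]-6-carboxylate | COC(=O)c1c(C)cc2c(c(C)c1=O)O[C@@]1(C2)[C@@H](C)CC[C@H](C(C)(C)O)[C@@]1(C)CCC(=O)OC | intermediate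
31 | lithium carboxylate of 32 | COC(=O)c1c(C)cc2c(c(C)c1=O)O[C@@]1(C2)[C@@H](C)CC[C@H](C(C)(C)O)[C@@]1(C)CCC(=O)[O-].[Li+] | intermediate
32 | CNP0448476.1, 3-[(1'S,2'R,3'S,6'S)-3'-(2-hydroxypropan-2-yl)-6-(methoxycarbonyl)-2',5,6',8-tetramethyl-7-oxo-3,7-dihydrospiro[cyclohepta[b]furan-2,1'-cyclohexan]-2'-yl]propanoic acid | COC(=O)c1c(C)cc2c(c(C)c1=O)O[C@@]1(C2)[C@@H](C)CC[C@H](C(C)(C)O)[C@@]1(C)CCC(=O)O | target

**Totals**
Total step count: 17 (fragment A 6 steps, fragment B 8 steps, union and endgame 3 steps).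
Longest linear sequence: 11 steps (steps 7–14, then 15–17, resorcinol to target).

**Steps most likely to fail and their fallbacks**

Step 15 (the proposed new coupling) may fail through binding or reduction of the troponoid by low-valent nickel, homocoupling of 26, or rearrangement of the epoxide. The fallback uses known chemistry, sets out from alkene 13 and bromotropone 26, and comes back at 30. A Heck reaction (Pd(OAc)2, P(t-Bu)3·HBF4, Cy2NMe, dioxane, 100 °C) joins 26 to the exocyclic alkene 13 and gives methyl 4-[(E)-{(2R,3S,6S)-3-(2-hydroxypropan-2-yl)-2-(3-methoxy-3-oxopropyl)-2,6-dimethylcyclohexylidene}methyl]-7-methoxy-2,6-dimethyl-5-oxocyclohepta-1,3,6-triene-1-carboxylate F7. Camphorsulfonic acid in wet CH2Cl2 at 0 °C then protonates the trisubstituted alkene at the arylmethine carbon. The tertiary ring cation is trapped by the tropone carbonyl oxygen from the axial face, anti to the axial methyl, and the resulting methoxytropylium ion loses methanol to give 30. In this variant the spiro centre is set by cation capture rather than by the epoxide.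

Step 12 may fail through double cyclopropanation, or through hydrolysis or isomerisation of the second enol ether in 23. The fallback sets out from 21 and comes back at 26, and it differentiates the two enol ethers before the ring expansion. Diene 21 is mono-acylated (Cl3CCOCl, 1.0 equiv, pyridine, CH2Cl2, 0 °C) to 2,2,2-trichloro-1-(2,4-dimethoxy-3,6-dimethylcyclohexa-1,4-dien-1-yl)ethan-1-one F3. Methanolysis (MeOH, cat. K2CO3) gives methyl 2,4-dimethoxy-3,6-dimethylcyclohexa-1,4-diene-1-carboxylate F4, whose push-pull double bond is inert to carbenes. Dibromocarbene (CHBr3, KOtBu, pentane, −40 °C) then adds only to the remaining electron-rich enol ether to give methyl 7,7-dibromo-1,3-dimethoxy-2,5-dimethylbicyclo[4.1.0]hept-3-ene-4-carboxylate F5. AgNO3/NaHCO3 in aqueous acetone opens it to methyl 5-bromo-2-methoxy-3,7-dimethyl-4-oxocyclohepta-1,5-diene-1-carboxylate F6, and DDQ dehydrogenates F6 to 26.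

Step 1 may fail because the enantioselectivity of an alkenyl Grignard addition to an α-methyl enone is uncertain. The fallback sets out from 1 and 2 and comes back at 8, replacing asymmetric catalysis by resolution. Ligand-free addition (CuBr·SMe2 5 mol%, THF, −40 °C; aq NH4Cl) gives racemic 2-methyl-3-(prop-1-en-2-yl)cyclohexan-1-one F1. Under the conditions of step 2 this gives racemic methyl 3-[(1R*,6R*)-1-methyl-2-oxo-6-(prop-1-en-2-yl)cyclohexyl]propanoate F2 (the non-isolated intermediates are the racemates of 3, 6 and 7). Preparative chiral SFC of F2 delivers the (1R,6R) enantiomer, which is 8.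

Further compounds
F1 | step 1 | racemic 2-methyl-3-(prop-1-en-2-yl)cyclohexan-1-one | CC(=C)C1CCCC(=O)C1C
F2 | step 1 | racemic methyl 3-[(1R*,6R*)-1-methyl-2-oxo-6-(prop-1-en-2-yl)cyclohexyl]propanoate | O=C1CCC[C@H](C(C)=C)[C@@]1(C)CCC(=O)OC.O=C1CCC[C@@H](C(C)=C)[C@]1(C)CCC(=O)OC
F3 | step 12 | 2,2,2-trichloro-1-(2,4-dimethoxy-3,6-dimethylcyclohexa-1,4-dien-1-yl)ethan-1-one | COC1=CC(C)C(C(=O)C(Cl)(Cl)Cl)=C(OC)C1C
F4 | step 12 | methyl 2,4-dimethoxy-3,6-dimethylcyclohexa-1,4-diene-1-carboxylate | COC(=O)C1=C(OC)C(C)C(OC)=CC1C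
F5 | step 12 | methyl 7,7-dibromo-1,3-dimethoxy-2,5-dimethylbicyclo[4.1.0]hept-3-ene-4-carboxylate | COC(=O)C1=C(OC)C(C)C2(OC)C(Br)(Br)C2C1C
F6 | step 12 | methyl 5-bromo-2-methoxy-3,7-dimethyl-4-oxocyclohepta-1,5-diene-1-carboxylate | COC(=O)C1=C(OC)C(C)C(=O)C(Br)=CC1C
F7 | step 15 | methyl 4-[(E)-{(2R,3S,6S)-3-(2-hydroxypropan-2-yl)-2-(3-methoxy-3-oxopropyl)-2,6-dimethylcyclohexylidene}methyl]-7-methoxy-2,6-dimethyl-5-oxocyclohepta-1,3,6-triene-1-carboxylate | COC(=O)C1=C(C)C=C(/C=C2\[C@@H](C)CC[C@H](C(C)(C)O)[C@@]2(C)CCC(=O)OC)C(=O)C(C)=C1OC
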